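**Retrosynthetic overview**
- Ring C of the target 14 is opened at O1–C2 to the 2'-hydroxyaryl β-methoxy enone 13, so the last step is an addition–elimination of the C8a hydroxyl on the methoxymethylene carbon.
- The strategy rests on ring A: oxygen on C8a, C7 and C6, the acyl carbon C4 on C4a, hydrogen on C5 and C8. Cutting C5–C6 and C4a–C8a gives a 1,3,4-trioxygenated butadiene (C8a–C8–C7–C6, diene 4) and a terminal ynone supplying C5 and C4a (11).
- Diene 4 comes from methyl 4-methoxy-3-oxobutanoate by two O-silylations. Ynone 11 comes from methyl 3,4,5-trimethoxyphenylacetate by formylation/O-methylation, Weinreb amide formation and ethynyl Grignard addition.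
- Ring order: ring B is purchased, ring A is built by [4+2] cycloaddition and aromatisation (step 6), ring C is closed last (step 7).

Key step: step 6

Remark: the target has no stereocenter. The C=C geometries of 2, 4, 7, 8, 11 and 13 are drawn as single isomers, but mixtures would serve, because each of these double bonds is re-formed (step 2), consumed in the aromatisation (step 6) or engaged in an addition–elimination (step 7).

**Route**

Step 1
Reactants: 1 methyl 4-methoxy-3-oxobutanoate
Product: 2 methyl (E)-4-methoxy-3-(trimethylsilyloxy)but-2-enoate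
Conditions: TMSCl, Et3N, toluene, rt; filtration, distillation
Reagents that add atoms: chlorotrimethylsilane, C[Si](C)(C)Cl
Why: Soft enolisation of the β-keto ester between its two carbonyl groups by Et3N and O-silylation at the ketone oxygen (silyl enol ether formation) should give the conjugated β-silyloxy enoate, the usual first stage in making a 1-alkoxy-1,3-bis(silyloxy)diene.

Step 2
Reactants: 2 methyl (E)-4-methoxy-3-(trimethylsilyloxy)but-2-enoate
Product: 4 (1Z,3Z)-1,4-dimethoxy-1,3-bis(trimethylsilyloxy)buta-1,3-diene, via lithium dienolate 3 (not isolated)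
Conditions: LiN(iPr)2, THF, −78 °C; then TMSCl, −78 °C → 0 °C; non-aqueous work-up, used crude
Reagents that add atoms: chlorotrimethylsilane, C[Si](C)(C)Cl
Why: LiN(iPr)2 should remove a γ-hydrogen (the CH2 next to the methoxy group) of the vinylogous carbonate to give the extended dienolate 3, which TMSCl traps on the ester oxygen as the silyl ketene acetal (γ-deprotonation/O-silylation); β-elimination is excluded because the methoxy group sits on the carbanion carbon itself.

Step 3
Reactants: 5 methyl 2-(3,4,5-trimethoxyphenyl)acetate
Product: 7 methyl (E)-3-methoxy-2-(3,4,5-trimethoxyphenyl)prop-2-enoate, via sodium enolate 6 (not isolated)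
Conditions: NaH, HCO2Me, DMF, 0 °C → rt; then Me2SO4, rt
Reagents that add atoms: methyl formate, COC=O; dimethyl sulfate, COS(=O)(=O)OC
Why: The crossed Claisen condensation with methyl formate is driven to the stabilised formyl-ester enolate 6, and the hard electrophile Me2SO4 in DMF should alkylate it on oxygen to the β-methoxyacrylate with the E isomer favoured.

Step 4
Reactants: 7 methyl (E)-3-methoxy-2-(3,4,5-trimethoxyphenyl)prop-2-enoate
Product: 8 (E)-N,3-dimethoxy-N-methyl-2-(3,4,5-trimethoxyphenyl)prop-2-enamide
Conditions: MeNH(OMe)·HCl, iPrMgCl, THF, −20 °C → 0 °C; aq NH4Cl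
Reagents that add atoms: N,O-dimethylhydroxylamine hydrochloride, CNOC.Cl
Why: The chloromagnesium amide made in the flask should replace the ester methoxy group by nucleophilic acyl substitution (direct Weinreb amide formation from an ester), the methoxymethylene carbon being a poor acceptor because of its donor oxygen and the flanking aryl group.

Step 5
Reactants: 8 (E)-N,3-dimethoxy-N-methyl-2-(3,4,5-trimethoxyphenyl)prop-2-enamide; 9 ethynylmagnesium bromide
Product: 11 (E)-1-methoxy-2-(3,4,5-trimethoxyphenyl)pent-1-en-4-yn-3-one, via magnesium chelate 10 (not isolated)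
Conditions: HC≡CMgBr (excess), THF, 0 °C → rt; inverse quench into cold 1 M aq HCl/Et2O; product kept cold and used promptly
Reagents that add atoms: none
Why: In this Weinreb ketone synthesis the alkynyl Grignard should add once to give the five-membered chelate 10, which is stable until the inverse acidic quench; the quench releases the ynone and protonates the liberated N,O-dimethylhydroxylamine before it can add to the terminal ynone, and the vinylogous-ester enol ether should tolerate brief cold dilute acid.

Step 6
Reactants: 4 (1Z,3Z)-1,4-dimethoxy-1,3-bis(trimethylsilyloxy)buta-1,3-diene; 11 (E)-1-methoxy-2-(3,4,5-trimethoxyphenyl)pent-1-en-4-yn-3-one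
Product: 13 (E)-1-(2,4-dihydroxy-5-methoxyphenyl)-3-methoxy-2-(3,4,5-trimethoxyphenyl)prop-2-en-1-one, via cycloadduct 12 (not isolated)
Conditions: 4 (1.5 equiv), toluene, 0 °C → rt (45 °C if slow); then 0.5 M aq HCl, THF, 0 °C, short contact; crude 13 carried on
Reagents that add atoms: none
Why: The diene, its HOMO raised by three oxygen donors, should add across the terminal ynone in a normal-demand [4+2] cycloaddition, either concerted and strongly asynchronous or as a Michael addition followed by closure of the allenolate onto the oxocarbenium carbon, forming C5–C6 and C4a–C8a to give cyclohexa-1,4-diene 12. The closest known reaction type is the Diels–Alder benzannulation of 1-alkoxy-1,3-bis(silyloxy)butadienes with acetylenic ketones and esters to resorcinol derivatives. Ring A is closed as a six-membered carbocycle by the cycloaddition itself; in the stepwise picture this is a 6-exo-trig attack of the allenolate carbon C4a on the ester-derived carbon C8a. Dilute acid then cleaves both silyl groups, the C8a ketal loses methanol to a cyclohexadienone, and this tautomerises by loss of the C6 hydrogen, so ring A appears with 8a-OH, 7-OH and 6-OMe and needs no protecting group; the two stereocenters of 12 (C6, C8a) vanish and none is set. The step needs regio- and chemoselectivity: the methoxy-bearing terminus C6 is the nucleophilic end because bonding there leaves positive charge stabilised by the oxygens on C7 and C8a, and it meets the unhindered β-carbon C5 of the ynone, which puts C8a ortho to the carbonyl and the methoxy group next to C5–H. The ynone is far more electrophilic than the donor-substituted, aryl-shielded methoxy enone, the absence of a Lewis acid disfavours the competing [3+3] mode through the ketone carbonyl, and any 13 that already closes ring C during the acid treatment converges on the target in step 7.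

Step 7
Reactants: 13 (E)-1-(2,4-dihydroxy-5-methoxyphenyl)-3-methoxy-2-(3,4,5-trimethoxyphenyl)prop-2-en-1-one
Product: 14 7-hydroxy-6-methoxy-3-(3,4,5-trimethoxyphenyl)-4H-chromen-4-one
Conditions: HCl (1.25 M in MeOH), rt → 50 °C
Reagents that add atoms: none
Why: Acid should activate the vinylogous ester so that the C8a hydroxyl (hydrogen-bonded to the C4 carbonyl; the C7 hydroxyl cannot reach) adds to the methoxymethylene carbon in a 6-endo-trig oxa-Michael addition and methanol is eliminated (addition–elimination), the aromatic 4-pyranone ring C being the thermodynamic sink as in the standard closure of 2'-hydroxyaryl β-alkoxy enones to chromones.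

**Compound list**
1 | methyl 4-methoxy-3-oxobutanoate | COCC(=O)CC(=O)OC | starting material
2 | methyl (E)-4-methoxy-3-(trimethylsilyloxy)but-2-enoate (E/Z mixture acceptable) | COC/C(O[Si](C)(C)C)=C\C(=O)OC | intermediate
3 | lithium 1,4-dimethoxy-3-(trimethylsilyloxy)buta-1,3-dien-1-olate (γ-deprotonated 2, geometry drawn as in 4) | CO/C=C(\O[Si](C)(C)C)/C=C(/OC)[O-].[Li+] | intermediate (not isolated)
4 | (1Z,3Z)-1,4-dimethoxy-1,3-bis(trimethylsilyloxy)buta-1,3-diene | CO/C=C(\O[Si](C)(C)C)/C=C(/OC)O[Si](C)(C)C | intermediate
5 | methyl 2-(3,4,5-trimethoxyphenyl)acetate | COC(=O)Cc1cc(OC)c(OC)c(OC)c1 | starting material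
6 | sodium (E)-3-methoxy-3-oxo-2-(3,4,5-trimethoxyphenyl)prop-1-en-1-olate | [Na+].[O-]/C=C(/C(=O)OC)c1cc(OC)c(OC)c(OC)c1 | intermediate (not isolated)
7 | methyl (E)-3-methoxy-2-(3,4,5-trimethoxyphenyl)prop-2-enoate | CO/C=C(/C(=O)OC)c1cc(OC)c(OC)c(OC)c1 | intermediate
8 | (E)-N,3-dimethoxy-N-methyl-2-(3,4,5-trimethoxyphenyl)prop-2-enamide | CO/C=C(/C(=O)N(C)OC)c1cc(OC)c(OC)c(OC)c1 | intermediate
9 | ethynylmagnesium bromide | C#C[Mg]Br | starting material
10 | bromomagnesium (E)-1-methoxy-3-[methoxy(methyl)amino]-2-(3,4,5-trimethoxyphenyl)pent-1-en-4-yn-3-olate (tetrahedral chelate, racemic at C3) | CO/C=C(/C(O[Mg]Br)(C#C)N(C)OC)c1cc(OC)c(OC)c(OC)c1 | intermediate (not isolated)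
11 | (E)-1-methoxy-2-(3,4,5-trimethoxyphenyl)pent-1-en-4-yn-3-one | CO/C=C(/C(=O)C#C)c1cc(OC)c(OC)c(OC)c1 | intermediate
12 | (E)-1-[3,6-dimethoxy-4,6-bis(trimethylsilyloxy)cyclohexa-1,4-dien-1-yl]-3-methoxy-2-(3,4,5-trimethoxyphenyl)prop-2-en-1-one (mixture of diastereomers at ring C3 and C6) | COC1C=C(C(=O)/C(=C/OC)c2cc(OC)c(OC)c(OC)c2)C(OC)(O[Si](C)(C)C)C=C1O[Si](C)(C)C | intermediate (not isolated)
13 | (E)-1-(2,4-dihydroxy-5-methoxyphenyl)-3-methoxy-2-(3,4,5-trimethoxyphenyl)prop-2-en-1-one | CO/C=C(/C(=O)c1cc(OC)c(O)cc1O)c1cc(OC)c(OC)c(OC)c1 | intermediate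
14 | 7-hydroxy-6-methoxy-3-(3,4,5-trimethoxyphenyl)-4H-chromen-4-one | COc1cc2c(=O)c(-c3cc(OC)c(OC)c(OC)c3)coc2cc1O | target

**Count and risks**

Total step count: 7. Longest linear sequence: 5 steps (5 → 7 → 8 → 11 → 13 → 14, steps 3 to 7); the diene branch (steps 1 and 2) joins at step 6.

Steps most likely to fail:

1. Step 6. The addition may stop after the first C–C bond, with silyl transfer to the allenolate giving an open-chain Michael adduct and ring A left unclosed. The terminal ynone may also oligomerise, or the diene may be protodesilylated before it reacts. The fallback buys ring A and sets out from ester 5. Saponification (LiOH, THF/H2O, rt) would give 2-(3,4,5-trimethoxyphenyl)acetic acid F1. This acid would acylate 4-methoxybenzene-1,3-diol at the carbon ortho to one hydroxyl and para to the other (BF3·OEt2, 85 °C, Friedel–Crafts acylation) to give the deoxybenzoin 1-(2,4-dihydroxy-5-methoxyphenyl)-2-(3,4,5-trimethoxyphenyl)ethan-1-one F2. Treatment with DMF, BF3·OEt2 and MsCl at 70 °C would formylate the active methylene and close ring C, coming back to the route at the target 14.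

2. Step 5. Addition of the weakly nucleophilic alkynyl Grignard to the donor-deactivated, aryl-hindered amide may be slow, and the released N,O-dimethylhydroxylamine may add to the terminal ynone during the quench. The fallback sets out from amide 8. Reduction with iBu2AlH (THF, −78 °C) would give (E)-3-methoxy-2-(3,4,5-trimethoxyphenyl)prop-2-enal F3. 1,2-Addition of ethynylmagnesium bromide 9 (THF, −78 °C, neutral work-up) would give (E)-1-methoxy-2-(3,4,5-trimethoxyphenyl)pent-1-en-4-yn-3-ol F4 (racemic). Oxidation with MnO2 (CH2Cl2, rt) would return to the route at ynone 11 without any amine in the flask.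

3. Step 4. The magnesium amide may attack the methoxymethylene carbon (amine-for-methoxy exchange by addition–elimination) instead of the ester carbonyl, or acyl substitution at the vinylogous carbonate may stay incomplete. The fallback sets out from ester 7. Saponification (LiOH, THF/MeOH/H2O, rt) would give (E)-3-methoxy-2-(3,4,5-trimethoxyphenyl)prop-2-enoic acid F5. Coupling with MeNH(OMe)·HCl (EDC·HCl, HOBt, iPr2NEt, CH2Cl2, rt), in which the free amine is too weak a Michael donor to touch the enol ether, would come back at amide 8.

Further compounds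
F1 | step 6 | 2-(3,4,5-trimethoxyphenyl)acetic acid | OC(=O)Cc1cc(OC)c(OC)c(OC)c1
F2 | step 6 | 1-(2,4-dihydroxy-5-methoxyphenyl)-2-(3,4,5-trimethoxyphenyl)ethan-1-one | COc1cc(C(=O)Cc2cc(OC)c(OC)c(OC)c2)c(O)cc1O
F3 | step 5 | (E)-3-methoxy-2-(3,4,5-trimethoxyphenyl)prop-2-enal | CO/C=C(/C=O)c1cc(OC)c(OC)c(OC)c1
F4 | step 5 | (E)-1-methoxy-2-(3,4,5-trimethoxyphenyl)pent-1-en-4-yn-3-ol (racemic) | CO/C=C(/C(O)C#C)c1cc(OC)c(OC)c(OC)c1
F5 | step 4 | (E)-3-methoxy-2-(3,4,5-trimethoxyphenyl)prop-2-enoic acid | CO/C=C(/C(=O)O)c1cc(OC)c(OC)c(OC)c1
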